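The earlier runs and the new flask come from a simulation for an exercise.

One flask to pick and 3 amounts to give: that is the task.

| flask | substrate | catalyst | temperature | remark | time |
|---|---|---|---|---|---|
| north | 1.1 M | 1.8 mol% | 0 °C | run made earlier |  |
| south-east | 1.8 M | 1.8 mol% | 35 °C | run made earlier |  |
| red | 0.80 M | 1.8 mol% | 5 °C |  | 2.5 h |
| teal | 0.80 M | 1.8 mol% | 65 °C |  | 2.5 h |
| violet | 0.80 M | 1.8 mol% | 35 °C |  | 2.5 h |

- north (time / h: intermediate / %, target / %): 0.333: 7.4, 1.6; 0.667: 8.8, 6.1; 1.00: 13.0, 5.8; 1.33: 11.8, 6.6; 2.00: 12.0, 6.3; 2.50: 13.4, 8.0
- south-east (time / min: intermediate / %, target / %): 2.50: 19.3, 8.7; 5.00: 19.9, 10.0; 6.00: 18.9, 10.2; 10.0: 20.1, 10.5; 15.0: 20.3, 8.2; 20.0: 22.0, 11.4; 30.0: 19.8, 8.2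

(each reading ± 1 percentage point)

- the best flask by amount of intermediate, in percent of the substrate charged; "all alike" if 1.5 percentage points covers them all (red / teal / violet / all alike)
- amount of intermediate at the end, in percent of the substrate charged, red
- amount of intermediate at the end, in percent of the substrate charged, teal
- amount of intermediate at the end, in percent of the substrate charged, violet

- the numbers in the tables scatter by 1 percentage point (one standard deviation)

Take time first. By hand, longer should give more. But the north readings slow after 1.00 h, and the south-east readings show no trend from 2.50 min. Intermediate plus target averages 19.2 % over the north readings from 1.00 h on and 29.6 % over the south-east readings. The north run may still be rising, as its last sum reads 21.4 %, so I take its average as a rough reading. The rest of the charge stands in neither column.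

My reckoning is that the substrate goes partly down an unread route that takes two substrate at a time. Then the final level is a split between two rates, and in their ratio time drops out. So I expect 2.5 h to do for red, which runs warmer than the north run.

Take the catalyst next. By hand, it should move intermediate into target. But every flask carries 1.8 mol%, so the readings cannot show its effect. I hold the intermediate's share of the sum at 66.7 %.

Now take charge and temperature. A route that pairs substrate should grow with charge, so I divide the lost part over the kept part by the charge. Call this the waste number, a selectivity factor per molar. It is 3.82 M⁻¹ for north and 1.32 M⁻¹ for south-east, so it is lower in the warmer run. This split between charge and temperature is my assumption, since the two runs differ in both.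

With a constant factor per degree, the waste number at 5 °C is 3.28 M⁻¹. At 65 °C, outside the runs, it is 0.530 M⁻¹.

Intermediate is then the share divided by one plus waste number times charge. That gives 18.4 % for red, 32.5 % for violet and 46.8 % for teal.

The forecast reads the levelling as “an equilibrium or a catalyst-limited ceiling”. It gives 11.5 % for red (8.5 % to 14.5 %), 18 % for teal (9 % to 27 %) and 15 % for violet (9 % to 21 %), and it picks teal. My teal amount is higher than the forecast's.

The flasks give 19.0 % in red, 40.8 % in teal and 30.2 % in violet, so teal is best.

    substrate → intermediate (k = 3.00 × 10⁻⁴ s⁻¹, Ea = 82.0 kJ mol⁻¹)
    catalyst + intermediate ⇌ catalyst + target (K = 0.620, k = 0.0220 M⁻¹ s⁻¹, Ea = 60.0 kJ mol⁻¹, ΔH = −5.00 kJ mol⁻¹)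
    2 substrate → self-condensation product (k = 0.00120 M⁻¹ s⁻¹, Ea = 65.0 kJ mol⁻¹)
    (constants at 5 °C)

Red ends with 68.7 % self-condensation product, counted as the substrate it holds, against 19.0 % intermediate and 11.4 % target. Its lost part over kept part is 2.26, where the waste number times the charge gave 2.62. Now raise red's substrate to 2.0 M and hold the temperature. The waste number times that charge is 6.56, so you expect 8.82 % intermediate. That neighbouring flask gives 10.7 % intermediate, beside 6.59 % target and 82.3 % self-condensation product.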